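## Structural features

The target is a germacrane-type ten-membered carbocycle, numbered here C1 (epoxide CH), C10 (fully substituted epoxide carbon carrying C14H2–O–isobutyryl), C9 (CH–OAc), C8, C7 (CH–isopropenyl), C6, C5=C4 (C4 carrying the methyl ester C15), C3 and C2; the configuration is 1R,7S,9S,10S. Two unsaturation sites stand in a 1,5-relationship: a trisubstituted trans epoxide across C1–C10 (C2 and C9 on opposite faces, so it derives from an E alkene) and a C4=C5 enoate whose ring carbons C3 and C6 are cis (CIP E, because the ester outranks C3). Three of the four stereocentres are contiguous (C9, C10, C1), with the C9 acetate and the epoxide oxygen syn along the extended C8–C9–C10–C1 chain (a threo pair); C7 stands alone, 1,3 to C9. Fragile points are the epoxide flanked by two acyloxy groups (acid, Lewis acid, Payne-type migration), two different esters on a 1,3-diol unit (acyl migration, base), the enoate (conjugate addition), the isopropenyl group (electrophilic oxidants, boranes, an excited enone) and every cis,trans-cyclodeca-1,5-diene on the way (Cope rearrangement). The real difficulty is the medium ring: closing ten atoms is unfavourable, and the ring must end with one cis and one trans trisubstituted alkene at defined positions before stereocentres can be placed on it. The plan avoids ring closure, because the diene C10=C1–C2–C3–C4=C5 is the open form of a bicyclo[2.2.0]hexane (C1, C2, C3, C4, C5, C10), so the ten-membered ring can be released from a 6-4-4 tricycle by breaking C1–C4 and C5–C10. The key step builds that tricycle by joining a cyclohexenone (C5=C10, with C9 as carbonyl, C14 on C10 and the C7 stereocentre) to a cyclobutene (C1=C4, with C15 on C4) through the new bonds C1–C10 and C4–C5.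

## Logic of the disconnections

23 to 22 to 21: the C14O–acyl bond is cut first, then the two epoxide C–O bonds at C1 and C10. The isobutyrate goes on last because the free C14 hydroxyl is the handle that steers the epoxidation. This removes two stereocentres and leaves an E alkene. The forward step must select one face of a hindered allylic alcohol that has a cis substituent on the distal alkene carbon, with only one free hydroxyl present.

21 to 20 to 19 to 18: the C14–O–Si and C9–O–acyl bonds are adjusted and the C9–H bond is cut (carbonyl reduction). This removes the C9 stereocentre and leaves 18 with C7 as its only stereocentre. The forward steps need a reagent-controlled 1,2-reduction of a hindered ring-trans enone, and the acetate must be in place before the silyl group is removed.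

18 to 17: the bonds C1–C4 and C5–C10 are reconnected (reverse of a thermal cycloreversion). This trades the ten-membered ring and both alkene geometries for a rigid tricycle made by cycloaddition. The forward opening must put the trans alkene at C1=C10 and the cis alkene at C4=C5, and must run below the temperature at which the product drains away by Cope rearrangement. For that reason C15 is already at the ester level in 17: it stabilises the C4 radical and biases the geometry.

17 to 13 (through 16, 15, 14): functional-group change at C15 only, ester back to the PMB-protected alcohol. The cyclobutene partner must be a donor-type alkyl alkene for the regiochemistry of the cycloaddition, so the ester cannot be present earlier. The forward steps must unveil and oxidise C15–O beside the C14 silyl ether, the ketone and the isopropenyl group.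

13 to 8 + 12: the bonds C1–C10 and C4–C5 are cut. This splits the skeleton into a ten-carbon and a five-carbon piece of similar complexity. The forward step must be head-to-tail (C4 to C5) and give the cis-anti-cis tricycle.

8 to 7 to 5 + 6: the C10–C14 bond is cut (one-carbon electrophile onto the enone α-carbon). The forward step needs an α-selective hydroxymethylation that leaves C7 alone.

5 to 3 to 1 + 2: the C5=C10 unsaturation is removed and the C7–isopropenyl bond is cut. This reaches two commercial compounds and makes C7 the product of a catalytic asymmetric 1,4-addition. The forward steps need high enantioselectivity and deprotonation on the side away from C7.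

12 to 11 to 10 to 9: ether C–O bond, then reduction level at C15, then the ring alkene by loss of HBr. All are functional-group changes on a four-membered ring that is bought intact.

## Other disconnections considered

Alternative 1: The cut is the C3–C4 single bond between an allylic methylene and the α-carbon of the enoate.
- Forward step: the open-chain (Z)-2-iodo enoate pinacol boronate A2, already carrying the epoxide, both silyl ethers and C7, is closed with PdCl2(dppf) and base. Zerovalent palladium inserts into the C4–I bond, the base-activated boronate transmetalates and reductive elimination gives the ten-membered bis-silyl ether A1.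
- In favour: both alkene geometries and all four stereocentres are fixed before the ring forms, and the coupling keeps the C4=C5 geometry. On certainty of alkene geometry this alternative is the better plan.
- Against: an sp3–sp2 coupling that closes a ten-membered ring works against transannular strain, so protodeboronation, β-hydride elimination and oligomerisation compete. A base-activated boronate sits beside an epoxide and an enoate. A2 needs a long linear synthesis in which C7 and the C9/C10/C1 triad are set on an open chain.
- Comparison: on structure the two plans are equal at the end (A1 is two deprotections and two acylations from the target, like 19 to 23). On mechanism the chosen plan is driven by strain release and the alternative is opposed by strain. On step economy the chosen plan reaches the ring in twelve steps, and A2 alone would be expected to cost more.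

Alternative 2: The cut is again C5–C10, but heterolytic and in a trans-decalin.
- Forward step: KOt-Bu deprotonates the tertiary C5 hydroxyl of the hydroxy mesylate A4. The alkoxide breaks C5–C10 anti to the equatorial C1 mesylate and gives the ten-membered β-keto ester A3.
- In favour: the anti-periplanar arrangement in the trans-decalin can only give the E C1=C10 alkene, and the reaction runs near room temperature, so there is no Cope drain. On the trans-alkene question this alternative is the better plan.
- Against: A3 has no oxygen at C9, so a late allylic oxidation would have to choose C9 over C2 and the isopropenyl allylic positions. The ring-cis enoate must still be made from the β-keto ester (enol triflate, then reduction) in a medium ring. The C5 alkoxide is β to the C4 ester, so retro-aldol cleavage of C4–C5 competes with the fragmentation. Five stereocentres are built in A4 to be destroyed.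
- Comparison: on structure A3 is further from the target than 18. On mechanism the two are equal in being ring openings driven by strain. On step economy the chosen plan is shorter.

Alternative 3: The cut is C7–C8, made by a sigmatropic ring contraction.
- Forward step: the β-hydroxy macrolactone A6 is converted into its dianion and silylated (LiN(i-Pr)2, then Me3SiCl). The silyl ketene acetal rearranges, C8 bonding to C7 while O–C12 breaks, to give the ten-membered β-hydroxy acid A5.
- In favour: a fourteen-membered lactone closes more easily than a ten-membered carbocycle. Both ring alkenes are made as open-chain alkenes and are spectators, so on alkene geometry this alternative is the better plan. The isopropenyl group and C7 are created in the ring-forming step, and the C9 oxygen is present from the start (equal to the chosen plan).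
- Against: the C8 carboxyl is superfluous and must be removed by radical decarboxylation next to a 1,5-diene, with a risk of transannular radical cyclisation. The dianion of a β-hydroxy ester can eliminate the C9 oxygen. Whether the rearrangement in a macrocycle goes through a chair or a boat decides C7, and this is not securely predictable. A6 with three defined trisubstituted alkenes is long to make.
- Comparison: on structure A5 needs more corrective steps than 18. On mechanism it is a concerted rearrangement with a stereochemical gamble at C7, against a stepwise photocycloaddition whose stereocentres do not matter. On step economy the chosen plan is shorter.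

Key step: step 8

Assumption: addition of 12 to 8 is drawn anti to the isopropenyl group. A facial isomer would differ only at centres that step 12 removes.

## Route

Step 1
Reactants: 1 cyclohex-2-en-1-one; 2 potassium trifluoro(prop-1-en-2-yl)borate
Product: 3 (S)-3-(prop-1-en-2-yl)cyclohexan-1-one
Conditions: Rh(acac)(C2H4)2 (3 mol %), (S)-BINAP (3.3 mol %), dioxane–H2O 10:1, 100 °C
Reagents that add atoms: none
Why: Rhodium-catalysed asymmetric 1,4-addition of an alkenylboron reagent (Hayashi–Miyaura reaction): the trifluoroborate hydrolyses to the boronic acid, the isopropenyl group is transferred to rhodium and adds to one enantioface of the enone held by the ligand, and water protonates the rhodium enolate. By analogy with aryl and 1-alkenyl transfer, (S)-BINAP should give the S ketone, which sets C7.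

Step 2
Reactants: 3 (S)-3-(prop-1-en-2-yl)cyclohexan-1-one
Product: 5 (S)-5-(prop-1-en-2-yl)cyclohex-2-en-1-one, via trimethylsilyl enol ether 4 (not isolated)
Conditions: LiN(i-Pr)2, Me3SiCl, THF, −78 °C; then Pd(OAc)2, MeCN, rt
Reagents that add atoms: none
Why: Saegusa–Ito oxidation: kinetic deprotonation with silylation in the same flask should take the proton on the side away from the isopropenyl-bearing carbon, the silyl enol ether is transferred to divalent palladium, and β-hydride elimination gives the enone and zerovalent palladium. The regioisomeric enol ether can only give achiral 3-isopropenylcyclohex-2-enone, which is removed by chromatography; C7 is not touched.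

Step 3
Reactants: 5 (S)-5-(prop-1-en-2-yl)cyclohex-2-en-1-one; 6 formaldehyde
Product: 7 (S)-2-(hydroxymethyl)-5-(prop-1-en-2-yl)cyclohex-2-en-1-one
Conditions: aq. CH2O (37 %), DMAP (20 mol %), THF–H2O, rt
Reagents that add atoms: none
Why: Morita–Baylis–Hillman hydroxymethylation: DMAP adds to the β-carbon, the enolate captures formaldehyde at the α-carbon and DMAP is expelled. β-Unsubstituted cyclohexenones are standard substrates, and C7 is remote from the reacting carbons.

Step 4
Reactants: 7 (S)-2-(hydroxymethyl)-5-(prop-1-en-2-yl)cyclohex-2-en-1-one
Product: 8 (S)-2-[(tert-butyldimethylsilyloxy)methyl]-5-(prop-1-en-2-yl)cyclohex-2-en-1-one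
Conditions: t-BuMe2SiCl, imidazole, CH2Cl2, 0 °C to rt
Reagents that add atoms: tert-butyldimethylsilyl chloride, CC(C)(C)[Si](C)(C)Cl
Why: Silylation of a primary allylic alcohol with a silyl chloride and imidazole. The ether prevents hydrogen bonding to the cyclobutene partner and retro-aldol loss of C14 later.

Step 5
Reactants: 9 ethyl 1-bromocyclobutane-1-carboxylate
Product: 10 cyclobut-1-ene-1-carboxylic acid
Conditions: KOH, PhMe, reflux; then aq. HCl
Reagents that add atoms: potassium hydroxide, [K+].[OH-]
Why: Base-induced dehydrobromination (E2) of the tertiary α-bromo ester with saponification in the same pot, the established entry to this acid; acidification frees it.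

Step 6
Reactants: 10 cyclobut-1-ene-1-carboxylic acid
Product: 11 (cyclobut-1-en-1-yl)methanol
Conditions: LiAlH4, Et2O, 0 °C
Reagents that add atoms: none
Why: Hydride reduction of a carboxylic acid to the primary alcohol. Attack is at the carboxyl carbon (1,2-reduction), which should leave the strained ring alkene in place at 0 °C.

Step 7
Reactants: 11 (cyclobut-1-en-1-yl)methanol
Product: 12 1-[(4-methoxybenzyloxy)methyl]cyclobut-1-ene
Conditions: NaH, 4-MeOC6H4CH2Cl, Bu4NI (cat.), THF, 0 °C to rt
Reagents that add atoms: 4-methoxybenzyl chloride, COc1ccc(CCl)cc1
Why: Williamson etherification of the sodium alkoxide with the benzylic chloride under iodide catalysis. The PMB ether is non-volatile, does not absorb above 300 nm and is removable by oxidation.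

Step 8
Reactants: 8 (S)-2-[(tert-butyldimethylsilyloxy)methyl]-5-(prop-1-en-2-yl)cyclohex-2-en-1-one; 12 1-[(4-methoxybenzyloxy)methyl]cyclobut-1-ene
Product: 13 cis-anti-cis 6-4-4 photoadduct (tricyclo[4.4.0.0(2,5)]decan-7-one with CH2OTBS on C10, CH2OPMB on C4 and isopropenyl on C7, anti to the cyclobutane)
Conditions: hν (λ ≥ 350 nm), 12 (5 equiv), CH2Cl2 (0.05 M, degassed), −40 °C
Reagents that add atoms: none
Why: Enone–alkene [2+2] photocycloaddition of the kind known for cyclohexenones and cyclobutenes: excitation of 8 and intersystem crossing give the twisted triplet enone, which adds to 12 stepwise through a triplet 1,4-diradical that closes after spin inversion. The central cyclobutane (C1, C10, C5, C4) is the only ring closed; it forms intermolecularly, one bond by radical addition and the second by recombination of the 1,4-diradical. The step needs head-to-tail regiochemistry (C4 to C5, C1 to C10), and two features of the substrates favour it: 12 is a donor-type alkyl alkene, and the head-to-head mode would have to join the two fully substituted carbons C10 and C4. C1 and C4 are cis because they lie in the four-membered ring of 12; C5 and C10 should be cis because a trans ring fusion on top of a bicyclo[2.2.0]hexane is far more strained. The two outer rings lie anti across the new cyclobutane because the CH2–CH2 bridge of 12 approaches away from the cyclohexanone ring. The enone face is chosen by C7: bonding at C5 occurs axially, anti to the pseudo-equatorial isopropenyl group. All four new centres are removed in step 12, so only the cis-anti-cis relationship matters and a facial isomer would converge. Light above 350 nm is absorbed only by the enone, and the excess of 12 at low temperature is meant to outrun capture of the triplet by the isopropenyl group.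

Step 9
Reactants: 13 cis-anti-cis 6-4-4 photoadduct
Product: 14 C15 alcohol of the tricycle (CH2OH on C4)
Conditions: DDQ, CH2Cl2–pH 7 buffer, 0 °C to rt
Reagents that add atoms: none
Why: Oxidative cleavage of the PMB ether: single-electron oxidation of the electron-rich arene by DDQ, then hydrolysis of the oxocarbenium ion. The silyl ether, the ketone and the isopropenyl group are inert to DDQ.

Step 10
Reactants: 14 C15 alcohol of the tricycle
Product: 16 C15 carboxylic acid of the tricycle, via C15 aldehyde 15 (not isolated)
Conditions: TEMPO (20 mol %), PhI(OAc)2, MeCN–pH 7 buffer, rt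
Reagents that add atoms: water, O
Why: Nitroxyl-catalysed oxidation with PhI(OAc)2 as terminal oxidant: the oxoammonium ion takes the neopentyl alcohol to the aldehyde, whose hydrate is oxidised again to the acid. The reagent should not touch the isopropenyl group, the ketone or the buffered silyl ether.

Step 11
Reactants: 16 C15 carboxylic acid of the tricycle
Product: 17 C15 methyl ester of the tricycle (keto ester, CO2Me on C4)
Conditions: MeI, K2CO3, DMF, rt
Reagents that add atoms: iodomethane, CI
Why: SN2 O-alkylation of the potassium carboxylate. K2CO3 does not enolise the hindered ketone to any useful extent, and alkylation of the open carboxylate gives the normal ester.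

Step 12
Reactants: 17 C15 methyl ester of the tricycle
Product: 18 methyl (1(10)E,4E,7S)-14-(tert-butyldimethylsilyloxy)-9-oxogermacra-1(10),4,11(12)-trien-15-oate (ten-membered dienone; C2 and C9 trans on C1=C10, C3 and C6 cis on C4=C5)
Conditions: PhMe (0.01 M, degassed), BHT (cat.), 160 °C, sealed tube
Reagents that add atoms: none
Why: Thermal cycloreversion of a bicyclo[2.2.0]hexane through its 1,4-diyl, known for enone–cyclobutene photoadducts: C1–C4 breaks first, helped by the ester on C4, then C5–C10, giving a cis,trans-cyclodeca-1,5-diene. The ester-delocalised radical at C4 should keep H5, not C6, beside its carbonyl group (allylic 1,3-strain), which puts C6 cis to C3 and therefore C9 trans to C2. No stereocentre is formed; the four cyclobutane centres are removed and C7 is untouched.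

Step 13
Reactants: 18 ten-membered dienone
Product: 19 methyl (1(10)E,4E,7S,9S)-14-(tert-butyldimethylsilyloxy)-9-hydroxygermacra-1(10),4,11(12)-trien-15-oate
Conditions: (R)-2-methyl-CBS-oxazaborolidine (20 mol %), catecholborane, PhMe, −78 °C
Reagents that add atoms: none
Why: Corey–Bakshi–Shibata reduction: the oxazaborolidine binds the carbonyl oxygen anti to the larger, fully substituted alkenyl carbon C10 and delivers hydride from catecholborane to one face; on this model the (R)-catalyst gives 9S. Catecholborane at −78 °C should leave the isopropenyl group, the enoate and the ester alone.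

Step 14
Reactants: 19 (9S)-allylic alcohol
Product: 20 methyl (1(10)E,4E,7S,9S)-9-acetoxy-14-(tert-butyldimethylsilyloxy)germacra-1(10),4,11(12)-trien-15-oate
Conditions: Ac2O, pyridine, DMAP (cat.), CH2Cl2, 0 °C to rt
Reagents that add atoms: acetic anhydride, CC(=O)OC(C)=O
Why: DMAP-catalysed acylation of the secondary allylic alcohol. It is done before C14 is unmasked so that only one free hydroxyl is present in step 16.

Step 15
Reactants: 20 (9S)-acetate
Product: 21 methyl (1(10)E,4E,7S,9S)-9-acetoxy-14-hydroxygermacra-1(10),4,11(12)-trien-15-oate
Conditions: HF·pyridine, pyridine, THF, 0 °C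
Reagents that add atoms: none
Why: Fluoride cleavage of the primary silyl ether under buffered, non-basic conditions, chosen to keep the C9 acetyl group from migrating to the new primary hydroxyl.

Step 16
Reactants: 21 C14 allylic alcohol
Product: 22 methyl (1R,4E,7S,9S,10S)-9-acetoxy-1,10-epoxy-14-hydroxygermacra-4,11(12)-dien-15-oate
Conditions: Ti(OiPr)4 (1.0 equiv), L-(+)-diisopropyl tartrate (1.2 equiv), t-BuOOH, 4 Å molecular sieves, CH2Cl2, −20 °C
Reagents that add atoms: tert-butyl hydroperoxide, CC(C)(C)OO
Why: Sharpless asymmetric epoxidation: the titanium tartrate binds the C14 alkoxide and the hydroperoxide and delivers oxygen to the alkene face fixed by the tartrate. For a primary allylic alcohol L-(+)-tartrate gives the 2S-type epoxy alcohol, here 1R,10S, and the E alkene becomes the trans epoxide. Only the allylic-alcohol alkene reacts, so the enoate and the isopropenyl group are spared, and the acetylated C9 oxygen cannot compete as a directing group.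

Step 17
Reactants: 22 epoxy alcohol
Product: 23 methyl (1R,4E,7S,9S,10S)-9-acetoxy-1,10-epoxy-14-(2-methylpropanoyloxy)germacra-4,11(12)-dien-15-oate (target)
Conditions: (i-PrCO)2O, Et3N, DMAP (cat.), CH2Cl2, 0 °C
Reagents that add atoms: isobutyric anhydride, CC(C)C(=O)OC(=O)C(C)C
Why: DMAP-catalysed acylation of the primary epoxy alcohol with the anhydride. Chloride-free, near-neutral conditions avoid opening of the epoxide and Payne-type migration.

## Compound list

1 | cyclohex-2-en-1-one | O=C1C=CCCC1 | starting material
2 | potassium trifluoro(prop-1-en-2-yl)borate | C=C(C)[B-](F)(F)F.[K+] | starting material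
3 | (S)-3-(prop-1-en-2-yl)cyclohexan-1-one | C=C(C)[C@H]1CCCC(=O)C1 | intermediate
4 | trimethyl{[(5S)-5-(prop-1-en-2-yl)cyclohex-1-en-1-yl]oxy}silane | C=C(C)[C@H]1CCC=C(O[Si](C)(C)C)C1 | intermediate
5 | (S)-5-(prop-1-en-2-yl)cyclohex-2-en-1-one | C=C(C)[C@H]1CC=CC(=O)C1 | intermediate
6 | formaldehyde | C=O | starting material
7 | (S)-2-(hydroxymethyl)-5-(prop-1-en-2-yl)cyclohex-2-en-1-one | C=C(C)[C@H]1CC=C(CO)C(=O)C1 | intermediate
8 | (S)-2-[(tert-butyldimethylsilyloxy)methyl]-5-(prop-1-en-2-yl)cyclohex-2-en-1-one | C=C(C)[C@H]1CC=C(CO[Si](C)(C)C(C)(C)C)C(=O)C1 | intermediate
9 | ethyl 1-bromocyclobutane-1-carboxylate | CCOC(=O)C1(Br)CCC1 | starting material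
10 | cyclobut-1-ene-1-carboxylic acid | OC(=O)C1=CCC1 | intermediate
11 | (cyclobut-1-en-1-yl)methanol | OCC1=CCC1 | intermediate
12 | 1-[(4-methoxybenzyloxy)methyl]cyclobut-1-ene | COc1ccc(COCC2=CCC2)cc1 | intermediate
13 | cis-anti-cis 6-4-4 photoadduct (CH2OTBS on C10, CH2OPMB on C4, isopropenyl on C7 anti to the cyclobutane) | C=C(C)[C@H]1C[C@@H]2[C@@]3(COCc4ccc(OC)cc4)CC[C@H]3[C@]2(CO[Si](C)(C)C(C)(C)C)C(=O)C1 | intermediate
14 | C15 alcohol of the tricycle | C=C(C)[C@H]1C[C@@H]2[C@@]3(CO)CC[C@H]3[C@]2(CO[Si](C)(C)C(C)(C)C)C(=O)C1 | intermediate
15 | C15 aldehyde of the tricycle | C=C(C)[C@H]1C[C@@H]2[C@@]3(C=O)CC[C@H]3[C@]2(CO[Si](C)(C)C(C)(C)C)C(=O)C1 | intermediate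
16 | C15 carboxylic acid of the tricycle | C=C(C)[C@H]1C[C@@H]2[C@@]3(C(=O)O)CC[C@H]3[C@]2(CO[Si](C)(C)C(C)(C)C)C(=O)C1 | intermediate
17 | C15 methyl ester of the tricycle (keto ester) | C=C(C)[C@H]1C[C@@H]2[C@@]3(C(=O)OC)CC[C@H]3[C@]2(CO[Si](C)(C)C(C)(C)C)C(=O)C1 | intermediate
18 | methyl (1(10)E,4E,7S)-14-(tert-butyldimethylsilyloxy)-9-oxogermacra-1(10),4,11(12)-trien-15-oate | C=C(C)[C@H]1C/C=C(/C(=O)OC)CC/C=C(\CO[Si](C)(C)C(C)(C)C)C(=O)C1 | intermediate
19 | methyl (1(10)E,4E,7S,9S)-14-(tert-butyldimethylsilyloxy)-9-hydroxygermacra-1(10),4,11(12)-trien-15-oate | C=C(C)[C@H]1C/C=C(/C(=O)OC)CC/C=C(\CO[Si](C)(C)C(C)(C)C)[C@@H](O)C1 | intermediate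
20 | methyl (1(10)E,4E,7S,9S)-9-acetoxy-14-(tert-butyldimethylsilyloxy)germacra-1(10),4,11(12)-trien-15-oate | C=C(C)[C@H]1C/C=C(/C(=O)OC)CC/C=C(\CO[Si](C)(C)C(C)(C)C)[C@@H](OC(C)=O)C1 | intermediate
21 | methyl (1(10)E,4E,7S,9S)-9-acetoxy-14-hydroxygermacra-1(10),4,11(12)-trien-15-oate | C=C(C)[C@H]1C/C=C(/C(=O)OC)CC/C=C(\CO)[C@@H](OC(C)=O)C1 | intermediate
22 | methyl (1R,4E,7S,9S,10S)-9-acetoxy-1,10-epoxy-14-hydroxygermacra-4,11(12)-dien-15-oate | C=C(C)[C@H]1C/C=C(/C(=O)OC)CC[C@H]2O[C@]2(CO)[C@@H](OC(C)=O)C1 | intermediate
23 | methyl (1R,4E,7S,9S,10S)-9-acetoxy-1,10-epoxy-14-(2-methylpropanoyloxy)germacra-4,11(12)-dien-15-oate | C=C(C)[C@H]1C/C=C(/C(=O)OC)CC[C@H]2O[C@]2(COC(=O)C(C)C)[C@@H](OC(C)=O)C1 | target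

## Step count and least certain steps

Total: 17 steps. Longest linear sequence: 14 steps (steps 1 to 4, then 8 to 17) from cyclohex-2-en-1-one; the cyclobutene branch (steps 5 to 7) joins at step 8.

Step 8 (key step).
- Most likely to go wrong: loss of the excited enone to paths other than head-to-tail addition to 12. The substrate is a 7-silyloxy carvone, and irradiated carvone is known to close onto its own isopropenyl group; an α-substituted enone also adds slowly to an external alkene, which gives this path and capture by the isopropenyl group of a second molecule more time. Head-to-head or trans-fused closure of the diradical is the second concern, and with no hydrogen on C10 a wrong ring fusion cannot be repaired by epimerisation.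
- Fallback: take the second alkene out of play. From 8, m-chloroperbenzoic acid (CH2Cl2, 0 °C) should epoxidise only the electron-rich isopropenyl group and give the oxirane-masked enone F1 (both epimers at the oxirane carbon). Irradiation of F1 with 12 as in step 8 gives the masked photoadduct F2. Deoxygenation of the 2,2-disubstituted oxirane through its iodohydrin (NaI, NaOAc, AcOH, then Zn) restores the isopropenyl group and returns to the route at 13.

Step 12.
- Most likely to go wrong: collapse of the diyl through the other chair, or equilibration of the first-formed dienone through the cis-divinylcyclohexanone by Cope and retro-Cope steps. Either way the trans alkene ends at C4=C5 and the ketone sits in a ring-cis enone, which medium rings favour; prolonged heating could also leave the divinylcyclohexanone as the sink.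
- Fallback: open the ring with C9 masked as a tetrahedral carbon, so that no ring enone can form and the ring-cis enoate is the more stable partner. From 17, Me3SiOCH2CH2OSiMe3 with catalytic Me3SiOTf (CH2Cl2, −78 to −20 °C) gives the ethylene ketal F3. Thermolysis as in step 12 gives the ketal diene F4. Pyridinium p-toluenesulfonate in wet acetone releases the ketone and returns to the route at 18.

Step 2.
- Most likely to go wrong: loss of regiocontrol in the deprotonation. The two α-methylene groups of a 3-substituted cyclohexanone differ little, and every enol ether formed toward C7 is lost as the achiral dienone.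
- Fallback: fix the regiochemistry under thermodynamic control with a carbon substituent that becomes C14. From 3, NaH and (MeO)2CO should carboxylate the less hindered α-carbon and give the β-keto ester F5. PhSeCl and pyridine give the selenide F6, and oxidation with NaIO4 with syn-elimination gives the enone ester F7. i-Bu2AlH reduces ketone and ester to the diol F8, t-BuMe2SiCl and imidazole silylate only the primary hydroxyl to give the mono-silyl ether F9, and MnO2 oxidises the allylic secondary alcohol. This returns to the route at 8 and bypasses 5 and 7.

Step 13.
- Most likely to go wrong: poor facial selectivity. The ketone lies in a ring whose conformation exposes one carbonyl face, and this substrate bias may oppose the catalyst; the twisted ring-trans enone may also not present C10 as the clearly larger group.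
- Fallback: accept substrate control and correct the centre by inversion. From 18, NaBH4 with CeCl3 (MeOH, −78 °C) reduces the ketone from the exposed face. If the product is the 9S alcohol it is 19; if it is the (9R)-allylic alcohol F10, a Mitsunobu reaction (PPh3, diisopropyl azodicarboxylate, AcOH) inverts C9 and installs the acetate in one operation, returning to the route at 20.

Step 16.
- Most likely to go wrong: a mismatch between the face demanded by the tartrate and the face exposed by the preferred conformer of the ring-trans alkene. Allylic alcohols with a cis substituent on the distal alkene carbon are also the slow class for this epoxidation, and the adjacent acetate lowers the reactivity of the alkene further.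
- Fallback: epoxidise without a directing group after the last acylation. From 21, (i-PrCO)2O, Et3N and DMAP give the diene diester F11. A Shi epoxidation (D-fructose-derived ketone, KHSO5, K2CO3 buffer, MeCN–dimethoxymethane–H2O, 0 °C) then selects the face of the trisubstituted E alkene by its spiro transition state; the enantiomeric ketone is used if the model assignment proves wrong. The electron-poor enoate and the less reactive 1,1-disubstituted isopropenyl group should be left alone. This arrives directly at 23.

## Further compounds

F1 | step 8 | (5S)-2-[(tert-butyldimethylsilyloxy)methyl]-5-(2-methyloxiran-2-yl)cyclohex-2-en-1-one (both oxirane epimers) | CC1(CO1)[C@H]2CC=C(CO[Si](C)(C)C(C)(C)C)C(=O)C2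
F2 | step 8 | oxirane-masked cis-anti-cis photoadduct | CC1(CO1)[C@H]2C[C@@H]3[C@@]4(COCc5ccc(OC)cc5)CC[C@H]4[C@]3(CO[Si](C)(C)C(C)(C)C)C(=O)C2
F3 | step 12 | ethylene ketal of the tricyclic keto ester | C=C(C)[C@H]1C[C@@H]2[C@@]3(C(=O)OC)CC[C@H]3[C@]2(CO[Si](C)(C)C(C)(C)C)C4(OCCO4)C1
F4 | step 12 | ethylene ketal of the ten-membered dienone | C=C(C)[C@H]1C/C=C(/C(=O)OC)CC/C=C(\CO[Si](C)(C)C(C)(C)C)C2(OCCO2)C1
F5 | step 2 | methyl (4S)-2-oxo-4-(prop-1-en-2-yl)cyclohexane-1-carboxylate | C=C(C)[C@H]1CCC(C(=O)OC)C(=O)C1
F6 | step 2 | methyl (4S)-2-oxo-1-(phenylselanyl)-4-(prop-1-en-2-yl)cyclohexane-1-carboxylate | C=C(C)[C@H]1CCC([Se]c2ccccc2)(C(=O)OC)C(=O)C1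
F7 | step 2 | methyl (4S)-6-oxo-4-(prop-1-en-2-yl)cyclohex-1-ene-1-carboxylate | C=C(C)[C@H]1CC=C(C(=O)OC)C(=O)C1
F8 | step 2 | (5S)-2-(hydroxymethyl)-5-(prop-1-en-2-yl)cyclohex-2-en-1-ol | C=C(C)[C@H]1CC=C(CO)C(O)C1
F9 | step 2 | (5S)-2-[(tert-butyldimethylsilyloxy)methyl]-5-(prop-1-en-2-yl)cyclohex-2-en-1-ol | C=C(C)[C@H]1CC=C(CO[Si](C)(C)C(C)(C)C)C(O)C1
F10 | step 13 | methyl (1(10)E,4E,7S,9R)-14-(tert-butyldimethylsilyloxy)-9-hydroxygermacra-1(10),4,11(12)-trien-15-oate | C=C(C)[C@H]1C/C=C(/C(=O)OC)CC/C=C(\CO[Si](C)(C)C(C)(C)C)[C@H](O)C1
F11 | step 16 | methyl (1(10)E,4E,7S,9S)-9-acetoxy-14-(2-methylpropanoyloxy)germacra-1(10),4,11(12)-trien-15-oate | C=C(C)[C@H]1C/C=C(/C(=O)OC)CC/C=C(\COC(=O)C(C)C)[C@@H](OC(C)=O)C1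
A1 | alternative 1 | ten-membered epoxy enoate, C9 triethylsilyl and C14 tert-butyldimethylsilyl ether | C=C(C)[C@H]1C/C=C(/C(=O)OC)CC[C@H]2O[C@]2(CO[Si](C)(C)C(C)(C)C)[C@@H](O[Si](CC)(CC)CC)C1
A2 | alternative 1 | open-chain (Z)-2-iodo enoate with C3 pinacol boronate, epoxide and both silyl ethers | C=C(C)[C@@H](C/C=C(\I)C(=O)OC)C[C@H](O[Si](CC)(CC)CC)[C@@]1(CO[Si](C)(C)C(C)(C)C)O[C@@H]1CCB1OC(C)(C)C(C)(C)O1
A3 | alternative 2 | ten-membered β-keto ester with E C1=C10 alkene (C4 either epimer) | C=C(C)[C@H]1CC(=O)C(C(=O)OC)CC/C=C(\CO[Si](C)(C)C(C)(C)C)CC1
A4 | alternative 2 | trans-decalin with C5 hydroxyl, equatorial C1 mesylate, angular CH2OTBS on C10 and CO2Me on C4 | C=C(C)[C@H]1C[C@@]2(O)C(C(=O)OC)CC[C@@H](OS(C)(=O)=O)[C@]2(CO[Si](C)(C)C(C)(C)C)CC1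
A5 | alternative 3 | ten-membered β-hydroxy acid (CO2H on C8, isopropenyl on C7) | C=C(C)[C@H]1C/C=C(/C(=O)OC)CC/C=C(\CO[Si](C)(C)C(C)(C)C)[C@@H](O)[C@@H]1C(=O)O
A6 | alternative 3 | fourteen-membered β-hydroxy macrolactone with (E)-allylic ester | O=C1C[C@H](O)/C(CO[Si](C)(C)C(C)(C)C)=C/CC/C(C(=O)OC)=C\C/C=C(\C)CO1
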